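Equal charges of substrate and partner look like a tie, and that is the pitfall: a reagent with a second drain can run out first from a level start.

common to all: substrate 0.10 M; free catalyst 6.2 mol%
- red: partner 0.67 equiv; run made earlier
- grey: partner 1.5 equiv; run made earlier
- flask: partner 1.00 equiv; time 20 h

| run | time / h | substrate / % | target / % |
|---|---|---|---|
| red | 1.00 | 63.1 | 35.7 |
| red | 2.00 | 46.0 | 53.0 |
| red | 3.00 | 39.1 | 59.8 |
| red | 6.00 | 34.9 | 64.9 |
| red | 12.0 | 34.4 | 64.3 |
| grey | 2.50 | 24.3 | 74.2 |
| grey | 5.00 | 14.5 | 86.4 |
| grey | 8.00 | 9.5 | 89.5 |
| grey | 10.0 | 9.0 | 90.7 |
| grey | 12.0 | 9.3 | 91.2 |

(readings scatter by 0.5 percentage points)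

* which holds at 20 h: what has brought the reaction to rest, or that it has not come to rest (no working catalyst is left / all of the substrate has reacted / forward and back rates have come level / it is still moving / the partner has run out first)
* conversion of substrate at 20 h
* amount of target at 20 h, in percent of the substrate charged
* amount of target if the flask were left three thousand times as long, in percent of the substrate charged

- the analysis behind the earlier runs scatters by 0.5 percentage points, standard deviation
- the reaction counts as stopped when no species that holds the substrate changes by six tenths of a point or more over the second half of the time

I write the balance of partner as charge = target + partner left + toll. The red run rests near 64.6% target from 0.67 equiv of partner. Taking its partner as used up, the partner toll, partner gone without becoming target per unit of target, reads 3.72%, a small difference of readings that carries their scatter.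

Now the rate. Let w be the rate per unit of partner still there, with partner reckoned from target. In the red run w is 0.761 h⁻¹ in the first hour and 0.805 h⁻¹ in the second, so with w level, the fall in rate by a factor 2.06 goes with partner running down. In the grey run w drops from 0.273 h⁻¹ to 0.0702 h⁻¹, a further factor 3.89, and I read that second brake as catalyst being lost. The flask's partner charge lies between those two, so I expect its early w to lie between 0.273 h⁻¹ and 0.761 h⁻¹, and to sag less than grey's. If its w held at 0.273 h⁻¹, the low end of that range, partner in the flask would halve every 2.54 h, about 7.88 halvings by 20 h. So I commit to this: the partner runs out first, and target stops near 96.4%.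

The forecast differs from mine: it is still moving, conversion 87%, target 86.3%, and 90.5% eventually, holding that “grey stalled because its catalyst died”.

    partner + free catalyst → catalyst intermediate A (k = 0.0580 L mol⁻¹ s⁻¹)
    catalyst intermediate A ⇌ catalyst intermediate B (K = 0.530, k = 0.0450 s⁻¹)
    substrate + catalyst intermediate B → catalyst intermediate C (k = 0.300 L mol⁻¹ s⁻¹)
    catalyst intermediate C → catalyst intermediate D (k = 4.50 s⁻¹)
    catalyst intermediate D → free catalyst + target (k = 0.0340 s⁻¹)
    partner + catalyst intermediate B → spent catalyst (k = 0.00980 L mol⁻¹ s⁻¹)

The flask gives the partner has run out first: conversion 94.8%, target 94.8%, and 94.8% after the long wait, with partner at 0%, substrate at 5.20% and spent catalyst at 41.9%. Its toll is 5.49%, above the red reading, so my figure stood 1.6 percentage points high. The flask charged with 1.70 equiv of partner, by the same balance, has a toll of 15.0%: target reaches 82.5%, 44% of its partner remains, and spent catalyst stands at >99.9%.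

The runs come from a simulation for substances that don't exist, noise included.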